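The α-methylene-γ-butyrolactone ring (O, C6, C7, C11, C12) fused to the ten-membered carbocycle is read as a terminal allene (C7=C11=C13), an enal carbonyl (C6=O) and CO2 (C12). Germacrane numbering is used: C6 is the lactone O–CH, C7 the ring-fusion CH, C11 the α-carbon, C12 the carbonyl, C13 the methylene. In one operation zerovalent nickel fixes CO2 on the central allene carbon (C11–C12), and the allylnickel carboxylate so formed adds through C7 to the tethered aldehyde (C6–C7), closing the carbocycle and, after acid, the lactone. The precursor is an acyclic (2E,6Z)-dodecatetraenal bearing the C2 and C9 silyloxy stereocenters, each set by a catalyst-controlled aldehyde addition.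

Key step: step 12

Remark: (S)-TRIP is (S)-3,3'-bis(2,4,6-triisopropylphenyl)-1,1'-binaphthyl-2,2'-diyl hydrogen phosphate; the (R,R)-bisphosphoramide is the pentane-1,5-diyl-linked bis(N,N'-dimethyl-1,1'-binaphthyl-2,2'-diamine phosphoramide). Their antipodes are assigned by analogy with their facial preference for aryl and alkenyl aldehydes; the face each step needs is stated, and the other antipode is taken if a model reaction shows the opposite sense.

Step 1
Reactants: 1 propargyl alcohol
Product: 3 (Z)-3-iodo-2-methylprop-2-en-1-ol, via alkenylmagnesium chelate 2 (not isolated)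
Conditions: MeMgBr (2.5 equiv), CuI (10 mol %), THF, −10 to 23 °C; then I2, −78 to 0 °C
Reagents that add atoms: methylmagnesium bromide C[Mg]Br; iodine [I][I]
Why: Copper-catalysed anti-carbomagnesiation of the propargylic alkoxide puts methyl on the proximal carbon and magnesium, held in a five-membered chelate, on the distal one, so iodinolysis with retention should give the (Z)-iodide (iodine cis to CH2OH).

Step 2
Reactants: 3 (Z)-3-iodo-2-methylprop-2-en-1-ol
Product: 4 (Z)-3-iodo-2-methylprop-2-enal
Conditions: MnO2, CH2Cl2, 23 °C; used crude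
Reagents that add atoms: none
Why: Allylic oxidation with MnO2 is neutral and heterogeneous, which should spare the (Z)-geometry of the sensitive iodoenal.

Step 3
Reactants: 4 (Z)-3-iodo-2-methylprop-2-enal
Product: 5 (1Z,3S)-1-iodo-2-methylhex-1-en-5-yn-3-ol
Conditions: allenylboronic acid pinacol ester (1.5 equiv), (S)-TRIP (5 mol %), 4 Å MS, toluene, −20 °C; aq. NaHCO3
Reagents that add atoms: 4,4,5,5-tetramethyl-2-(propa-1,2-dienyl)-1,3,2-dioxaborolane C=C=CB1OC(C)(C)C(C)(C)O1
Why: Chiral phosphoric acid-catalysed propargylboration runs through a closed six-membered SE2' transition state held by the acid, and the (S)-acid should direct the allenylboronate to the Si face of 4 to set C9 (S).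

Step 4
Reactants: 5 (1Z,3S)-1-iodo-2-methylhex-1-en-5-yn-3-ol
Product: 6 triethyl{[(1Z,3S)-1-iodo-2-methylhex-1-en-5-yn-3-yl]oxy}silane
Conditions: TESCl, imidazole, CH2Cl2, 0 °C
Reagents that add atoms: chlorotriethylsilane CC[Si](Cl)(CC)CC
Why: Standard silylation of a secondary alcohol; the triethylsilyl group should survive steps 5–11 yet leave before the tert-butyldimethylsilyl groups.

Step 5
Reactants: 6 triethyl{[(1Z,3S)-1-iodo-2-methylhex-1-en-5-yn-3-yl]oxy}silane
Product: 8 triethyl{[(1Z,3S)-1-iodo-2-methylhepta-1,5,6-trien-3-yl]oxy}silane, via Mannich base 7 (not isolated)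
Conditions: (CH2O)n, CuI (0.5 equiv), Cy2NH, 1,4-dioxane, reflux
Reagents that add atoms: formaldehyde (as paraformaldehyde) C=O
Why: Crabbé homologation, in which the Mannich base from alkyne, formaldehyde and Cy2NH undergoes copper-assisted 1,5-hydride transfer and loss of the imine to give the terminal allene; without palladium or ligand the hindered vinyl iodide and C9 should be untouched.

Step 6
Reactants: 8 triethyl{[(1Z,3S)-1-iodo-2-methylhepta-1,5,6-trien-3-yl]oxy}silane
Product: 10 (2Z,4S)-3-methyl-4-(triethylsilyloxy)octa-2,6,7-trienal, via vinyllithium 9 (not isolated)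
Conditions: t-BuLi (2.05 equiv), Et2O, −78 °C; DMF, −78 to 0 °C; H2O
Reagents that add atoms: N,N-dimethylformamide CN(C)C=O
Why: Iodine–lithium exchange proceeds with retention of the (Z)-geometry and, at −78 °C in ether, should outrun allene metalation and 1,4-O-to-C silyl migration, so formylation with DMF gives the (Z)-enal.

Step 7
Reactants: 11 ethyl 3-methylbut-2-enoate
Product: 13 tert-butyl[(1-ethoxy-3-methylbuta-1,3-dienyl)oxy]dimethylsilane, via lithium dienolate 12 (not isolated)
Conditions: LiN(iPr)2, THF, −78 °C; TBSCl, DMPU, −78 to 0 °C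
Reagents that add atoms: tert-butyldimethylsilyl chloride CC(C)(C)[Si](C)(C)Cl
Why: γ-Deprotonation of the senecioate gives the extended lithium dienolate, which silylates on oxygen to the silyl dienol ether needed for the vinylogous Mukaiyama aldol.

Step 8
Reactants: 10 (2Z,4S)-3-methyl-4-(triethylsilyloxy)octa-2,6,7-trienal; 13 tert-butyl[(1-ethoxy-3-methylbuta-1,3-dienyl)oxy]dimethylsilane
Product: 14 ethyl (2E,5R,6Z,8S)-5-hydroxy-3,7-dimethyl-8-(triethylsilyloxy)dodeca-2,6,10,11-tetraenoate
Conditions: SiCl4 (1.1 equiv), (R,R)-bisphosphoramide (5 mol %), iPr2NEt (10 mol %), CH2Cl2, −78 °C; aq. NaHCO3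
Reagents that add atoms: none
Why: In this Lewis-base-activated SiCl4 vinylogous Mukaiyama aldol the phosphoramide-bound silyl cation activates the enal, the dienolate attacks through its γ-carbon on the Re face exposed by the (R,R)-catalyst to set C2 (R) under catalyst control, and the s-trans dienolate should give the (E)-enoate.

Step 9
Reactants: 14 ethyl (2E,5R,6Z,8S)-5-hydroxy-3,7-dimethyl-8-(triethylsilyloxy)dodeca-2,6,10,11-tetraenoate
Product: 15 ethyl (2E,5R,6Z,8S)-5-(tert-butyldimethylsilyloxy)-3,7-dimethyl-8-(triethylsilyloxy)dodeca-2,6,10,11-tetraenoate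
Conditions: TBSOTf, 2,6-lutidine, CH2Cl2, −78 °C
Reagents that add atoms: tert-butyldimethylsilyl triflate CC(C)(C)[Si](C)(C)OS(=O)(=O)C(F)(F)F
Why: Silylation of the secondary allylic alcohol with the triflate under buffered conditions should leave the triethylsilyl ether in place.

Step 10
Reactants: 15 ethyl (2E,5R,6Z,8S)-5-(tert-butyldimethylsilyloxy)-3,7-dimethyl-8-(triethylsilyloxy)dodeca-2,6,10,11-tetraenoate
Product: 16 (2E,5R,6Z,8S)-5-(tert-butyldimethylsilyloxy)-3,7-dimethyl-8-(triethylsilyloxy)dodeca-2,6,10,11-tetraen-1-ol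
Conditions: iBu2AlH (2.2 equiv), CH2Cl2, −78 °C; aq. KNaC4H4O6 (potassium sodium tartrate)
Reagents that add atoms: none
Why: 1,2-Reduction of the enoate by iBu2AlH at −78 °C should give the (E)-allylic alcohol without touching the allene or the silyl ethers.

Step 11
Reactants: 16 (2E,5R,6Z,8S)-5-(tert-butyldimethylsilyloxy)-3,7-dimethyl-8-(triethylsilyloxy)dodeca-2,6,10,11-tetraen-1-ol
Product: 17 (2E,5R,6Z,8S)-5-(tert-butyldimethylsilyloxy)-3,7-dimethyl-8-(triethylsilyloxy)dodeca-2,6,10,11-tetraenal
Conditions: MnO2, CH2Cl2, 23 °C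
Reagents that add atoms: none
Why: MnO2 oxidises only the allylic alcohol and should give the (E)-enal without isomerisation.

Step 12
Reactants: 17 (2E,5R,6Z,8S)-5-(tert-butyldimethylsilyloxy)-3,7-dimethyl-8-(triethylsilyloxy)dodeca-2,6,10,11-tetraenal
Product: 22 (2R,6R,7S,9S)-2-(tert-butyldimethylsilyloxy)-9-hydroxygermacra-1(10)Z,4E,11(13)-trien-12,6-olide, via nickelalactone 18 (not isolated), via nickel alkoxide carboxylate 19 (not isolated), via hydroxy acid 20 (not isolated), via triethylsilyl lactone 21 (not isolated)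
Conditions: Ni(cod)2 (1.1 equiv), DBU (2.5 equiv), CO2 (1 atm), THF, 0 °C, 17 added over 8 h (2 mM); then 1 M HCl, 0 °C; crude in MeOH, PPTS, 23 °C
Reagents that add atoms: carbon dioxide O=C=O
Why: Zerovalent nickel carrying DBU couples CO2 oxidatively with the terminal C11=C13 π-bond of the allene to give nickelalactone 18 (C11–C12 bond), an allylnickel carboxylate of divalent nickel whose γ-carbon C7 adds to the tethered enal carbonyl C6 through a closed, chair-like six-membered transition state (C6–C7 bond); acid then releases hydroxy acid 20, which lactonises, and PPTS in MeOH removes the triethylsilyl group. The closest known reaction type is the nickel-mediated sequential coupling of terminal allenes, CO2 and aryl or conjugated aldehydes to α-methylene-γ-butyrolactones, used here in a ring-closing mode with the aldehyde present from the start. The ten-membered carbocycle closes by allylmetal addition to the aldehyde (10-exo-trig at C6, the mode known from chromium-mediated allylations to germacranolides), the γ-lactone by 5-exo-trig acyl substitution of the C12 carboxyl by the C6 hydroxyl. The 6,7-trans relationship should follow from the chair in which C5 and C8 are both equatorial, reached because the allylnickel is stereochemically labile (η3/η1) and favoured because the (4E,1(10)Z) tether spans two equatorial positions without transannular strain; the absolute sense at C6 and C7 is relayed from C9, whose bulky silyloxy group next to C8 should take the outward, pseudo-equatorial position on the forming ring, with the C2 silyloxy group acting in the same sense. The step needs chemoselectivity (CO2 fixation on the allene before nickel engages the enal), regioselectivity (CO2 on the central carbon, the aldehyde on C7 and not C13) and ring closure over oligomerisation, which the higher affinity of the allene for zerovalent nickel under CO2, the chelated σ-allyl bound at C13 and slow addition at high dilution should secure.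

Step 13
Reactants: 23 ethyl but-2-ynoate
Product: 25 ethyl (Z)-2-(hydroxymethyl)but-2-enoate, via vinylalane 24 (not isolated)
Conditions: iBu2AlH, NMO, THF, 0 °C; then CH2O (cracked from (CH2O)n), 0 to 23 °C; aq. KNaC4H4O6
Reagents that add atoms: formaldehyde C=O
Why: syn-Hydroalumination of the ynoate (hydride to C3, aluminium to C2) gives the α-alumino enoate with ester and methyl cis, and its addition to formaldehyde with retention (vinylalumination, a Baylis–Hillman-type product) should give the (Z)-ester.

Step 14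
Reactants: 25 ethyl (Z)-2-(hydroxymethyl)but-2-enoate
Product: 26 ethyl (Z)-2-[(tert-butyldimethylsilyloxy)methyl]but-2-enoate
Conditions: TBSCl, imidazole, DMF, 23 °C
Reagents that add atoms: tert-butyldimethylsilyl chloride CC(C)(C)[Si](C)(C)Cl
Why: Standard silylation of the primary allylic alcohol, so that the acid cannot acylate itself in step 16.

Step 15
Reactants: 26 ethyl (Z)-2-[(tert-butyldimethylsilyloxy)methyl]but-2-enoate
Product: 27 (Z)-2-[(tert-butyldimethylsilyloxy)methyl]but-2-enoic acid
Conditions: LiOH, THF/H2O, 0 to 23 °C; 1 M HCl to pH 4, 0 °C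
Reagents that add atoms: lithium hydroxide (aqueous) [Li+].[OH-]
Why: Saponification with LiOH at or below 23 °C should cleave the ethyl ester without Z-to-E isomerisation or loss of the silyl ether.

Step 16
Reactants: 27 (Z)-2-[(tert-butyldimethylsilyloxy)methyl]but-2-enoic acid; 22 (2R,6R,7S,9S)-2-(tert-butyldimethylsilyloxy)-9-hydroxygermacra-1(10)Z,4E,11(13)-trien-12,6-olide
Product: 29 (2R,6R,7S,9S)-2-(tert-butyldimethylsilyloxy)-9-{(Z)-2-[(tert-butyldimethylsilyloxy)methyl]but-2-enoyloxy}germacra-1(10)Z,4E,11(13)-trien-12,6-olide, via mixed anhydride 28 (not isolated)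
Conditions: 2,4,6-Cl3C6H2COCl, Et3N, THF, 23 °C; then 22, DMAP, toluene, 23 °C
Reagents that add atoms: none
Why: Yamaguchi esterification through the mixed anhydride acylates the only free hydroxyl (C9) and is the usual choice for angelate-type acids because it should not isomerise the (Z)-olefin.

Step 17
Reactants: 29 (2R,6R,7S,9S)-2-(tert-butyldimethylsilyloxy)-9-{(Z)-2-[(tert-butyldimethylsilyloxy)methyl]but-2-enoyloxy}germacra-1(10)Z,4E,11(13)-trien-12,6-olide
Product: 30 (2R,6R,7S,9S)-2-hydroxy-9-[(Z)-2-(hydroxymethyl)but-2-enoyloxy]germacra-1(10)Z,4E,11(13)-trien-12,6-olide (CNP0273961.1)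
Conditions: HF·pyridine, pyridine, THF, 0 to 23 °C
Reagents that add atoms: none
Why: Buffered HF·pyridine should cleave both tert-butyldimethylsilyl ethers while leaving the α-methylene lactone, the ester and the allylic alcohols intact.

Compound list
1 | prop-2-yn-1-ol (propargyl alcohol) | C#CCO | starting material
2 | chelated (Z)-alkenylmagnesium alkoxide, 4-methyl-2,5-dihydro-1,2-oxamagnesole (not isolated; MgBr2 and THF not drawn) | CC1=C[Mg]OC1 | intermediate
3 | (Z)-3-iodo-2-methylprop-2-en-1-ol | OC/C(C)=C\I | intermediate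
4 | (Z)-3-iodo-2-methylprop-2-enal | O=C/C(C)=C\I | intermediate
5 | (1Z,3S)-1-iodo-2-methylhex-1-en-5-yn-3-ol | C#CC[C@H](O)/C(C)=C\I | intermediate
6 | triethyl{[(1Z,3S)-1-iodo-2-methylhex-1-en-5-yn-3-yl]oxy}silane | C#CC[C@H](O[Si](CC)(CC)CC)/C(C)=C\I | intermediate
7 | (5S,6Z)-N,N-dicyclohexyl-7-iodo-6-methyl-5-(triethylsilyloxy)hept-6-en-2-yn-1-amine (Mannich base, not isolated) | C1CCC(CC1)N(CC#CC[C@H](O[Si](CC)(CC)CC)/C(C)=C\I)C1CCCCC1 | intermediate
8 | triethyl{[(1Z,3S)-1-iodo-2-methylhepta-1,5,6-trien-3-yl]oxy}silane | C=C=CC[C@H](O[Si](CC)(CC)CC)/C(C)=C\I | intermediate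
9 | [(1Z,3S)-2-methyl-3-(triethylsilyloxy)hepta-1,5,6-trienyl]lithium (not isolated) | [Li]/C=C(/C)[C@@H](O[Si](CC)(CC)CC)CC=C=C | intermediate
10 | (2Z,4S)-3-methyl-4-(triethylsilyloxy)octa-2,6,7-trienal | O=C/C=C(/C)[C@@H](O[Si](CC)(CC)CC)CC=C=C | intermediate
11 | ethyl 3-methylbut-2-enoate | CCOC(=O)C=C(C)C | starting material
12 | lithium 1-ethoxy-3-methylbuta-1,3-dien-1-olate (not isolated) | [Li]OC(OCC)=CC(C)=C | intermediate
13 | tert-butyl[(1-ethoxy-3-methylbuta-1,3-dienyl)oxy]dimethylsilane | CCOC(O[Si](C)(C)C(C)(C)C)=CC(C)=C | intermediate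
14 | ethyl (2E,5R,6Z,8S)-5-hydroxy-3,7-dimethyl-8-(triethylsilyloxy)dodeca-2,6,10,11-tetraenoate | CCOC(=O)/C=C(\C)C[C@@H](O)/C=C(/C)[C@@H](O[Si](CC)(CC)CC)CC=C=C | intermediate
15 | ethyl (2E,5R,6Z,8S)-5-(tert-butyldimethylsilyloxy)-3,7-dimethyl-8-(triethylsilyloxy)dodeca-2,6,10,11-tetraenoate | CCOC(=O)/C=C(\C)C[C@@H](O[Si](C)(C)C(C)(C)C)/C=C(/C)[C@@H](O[Si](CC)(CC)CC)CC=C=C | intermediate
16 | (2E,5R,6Z,8S)-5-(tert-butyldimethylsilyloxy)-3,7-dimethyl-8-(triethylsilyloxy)dodeca-2,6,10,11-tetraen-1-ol | OC/C=C(\C)C[C@@H](O[Si](C)(C)C(C)(C)C)/C=C(/C)[C@@H](O[Si](CC)(CC)CC)CC=C=C | intermediate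
17 | (2E,5R,6Z,8S)-5-(tert-butyldimethylsilyloxy)-3,7-dimethyl-8-(triethylsilyloxy)dodeca-2,6,10,11-tetraenal | O=C/C=C(\C)C[C@@H](O[Si](C)(C)C(C)(C)C)/C=C(/C)[C@@H](O[Si](CC)(CC)CC)CC=C=C | intermediate
18 | nickelalactone, the 3-alkylidene-1-oxa-2-nickelacyclopentan-5-one (allylnickel carboxylate of divalent nickel) from 17 and CO2 (not isolated; DBU on nickel not drawn) | O=C1O[Ni]CC1=CC[C@H](O[Si](CC)(CC)CC)/C(C)=C\[C@H](O[Si](C)(C)C(C)(C)C)C/C(C)=C/C=O | intermediate
19 | ring-closed divalent-nickel alkoxide carboxylate chelate (not isolated; DBU not drawn) | C=C1C(=O)O[Ni]O[C@@H]2/C=C(\C)C[C@@H](O[Si](C)(C)C(C)(C)C)/C=C(/C)[C@@H](O[Si](CC)(CC)CC)C[C@@H]12 | intermediate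
20 | (2R,6R,7S,9S)-2-(tert-butyldimethylsilyloxy)-6-hydroxy-9-(triethylsilyloxy)germacra-1(10)Z,4E,11(13)-trien-12-oic acid (not isolated) | C=C(C(=O)O)[C@@H]1C[C@H](O[Si](CC)(CC)CC)/C(C)=C\[C@H](O[Si](C)(C)C(C)(C)C)C/C(C)=C/[C@H]1O | intermediate
21 | (2R,6R,7S,9S)-2-(tert-butyldimethylsilyloxy)-9-(triethylsilyloxy)germacra-1(10)Z,4E,11(13)-trien-12,6-olide (not isolated) | C=C1C(=O)O[C@@H]2/C=C(\C)C[C@@H](O[Si](C)(C)C(C)(C)C)/C=C(/C)[C@@H](O[Si](CC)(CC)CC)C[C@@H]12 | intermediate
22 | (2R,6R,7S,9S)-2-(tert-butyldimethylsilyloxy)-9-hydroxygermacra-1(10)Z,4E,11(13)-trien-12,6-olide | C=C1C(=O)O[C@@H]2/C=C(\C)C[C@@H](O[Si](C)(C)C(C)(C)C)/C=C(/C)[C@@H](O)C[C@@H]12 | intermediate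
23 | ethyl but-2-ynoate | CC#CC(=O)OCC | starting material
24 | ethyl (E)-2-(diisobutylalumanyl)but-2-enoate (not isolated) | CCOC(=O)/C(=C\C)[Al](CC(C)C)CC(C)C | intermediate
25 | ethyl (Z)-2-(hydroxymethyl)but-2-enoate | CCOC(=O)/C(=C\C)CO | intermediate
26 | ethyl (Z)-2-[(tert-butyldimethylsilyloxy)methyl]but-2-enoate | CCOC(=O)/C(=C\C)CO[Si](C)(C)C(C)(C)C | intermediate
27 | (Z)-2-[(tert-butyldimethylsilyloxy)methyl]but-2-enoic acid | OC(=O)/C(=C\C)CO[Si](C)(C)C(C)(C)C | intermediate
28 | (Z)-2-[(tert-butyldimethylsilyloxy)methyl]but-2-enoic 2,4,6-trichlorobenzoic anhydride (not isolated) | O=C(OC(=O)/C(=C\C)CO[Si](C)(C)C(C)(C)C)c1c(Cl)cc(Cl)cc1Cl | intermediate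
29 | (2R,6R,7S,9S)-2-(tert-butyldimethylsilyloxy)-9-{(Z)-2-[(tert-butyldimethylsilyloxy)methyl]but-2-enoyloxy}germacra-1(10)Z,4E,11(13)-trien-12,6-olide | C=C1C(=O)O[C@@H]2/C=C(\C)C[C@@H](O[Si](C)(C)C(C)(C)C)/C=C(/C)[C@@H](OC(=O)/C(=C\C)CO[Si](C)(C)C(C)(C)C)C[C@@H]12 | intermediate
30 | (2R,6R,7S,9S)-2-hydroxy-9-[(Z)-2-(hydroxymethyl)but-2-enoyloxy]germacra-1(10)Z,4E,11(13)-trien-12,6-olide (CNP0273961.1) | C=C1C(=O)O[C@@H]2/C=C(\C)C[C@@H](O)/C=C(/C)[C@@H](OC(=O)/C(=C\C)CO)C[C@@H]12 | target

Total step count: 17. Longest linear sequence: 13 (steps 1–6, 8–12, 16, 17).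

Steps most likely to fail

Step 12. Three processes may defeat it:
- zerovalent nickel may bind or reductively couple the enal before CO2 is fixed on the allene;
- intermolecular allylation (oligomerisation) may outrun closure of the ten-membered ring;
- the allylnickel may react through the kinetic (Z)-allyl geometry or the wrong face, eroding the 6,7-trans relationship or its sense relative to C9.

Fallback, setting out from 17: 9-bromo-9-borabicyclo[3.3.1]nonane (CH2Cl2, −78 °C, high dilution) should bromoborate the terminal C11=C13 bond, boron to C13 and bromide to C11, to give the 2-bromoallylborane F1 (not isolated). After 1,3-boron shift to its (E)-isomer, F1 allylborates the tethered enal through C7 in a closed chair and, after aqueous NaHCO3, gives the ring-closed 2-bromoallyl carbinol F2. Pd(PPh3)4 (zerovalent palladium, 5 mol %), CO (1 atm) and Et3N in MeCN at 60 °C then carbonylate the alkenyl bromide with capture by the C6 hydroxyl. This gives triethylsilyl lactone 21, where the route is rejoined (PPTS, MeOH, to 22). The two bonds are then made in two flasks by known haloboration–allylboration and carbonylative lactonisation.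

Step 8. The enal may isomerise from Z to E under Lewis-acid activation, facial control by the catalyst may be poor, or attack through the s-cis dienolate may give the (Z)-enoate, which lactonises.

Fallback, setting out from 10: propargylboration with the allenylboronate of step 3 under (R)-TRIP (Re face) gives the homopropargylic alcohol F3, and silylation (TBSOTf, 2,6-lutidine) gives the silyl ether F4. Zirconium-catalysed carboalumination (Me3Al, Cp2ZrCl2, CH2Cl2) then gives the (E)-alkenylalane F5 (not isolated), and its hydroxymethylation with paraformaldehyde gives allylic alcohol 16, where the route is rejoined. C2 then comes from a closed transition state and the (E)-olefin from syn-carbometalation, in the same number of steps.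

Step 5. Copper-mediated coupling of the vinyl iodide with the terminal alkyne, alkyne homocoupling, or thermal loss of the triethylsilyl group at reflux may compete with allene formation.

Fallback, setting out from 6: deprotonation of the alkyne with LiN(iPr)2 (THF, −78 °C) and addition to paraformaldehyde gives the propargylic alcohol F6. Mitsunobu reaction with 2-nitrobenzenesulfonylhydrazide (PPh3, diethyl azodicarboxylate, THF, −15 °C) gives the sulfonylhydrazine F7 (not isolated). At 23 °C F7 loses the sulfinic acid to give the propargylic diazene F8 (not isolated), whose retro-ene loss of N2 gives allene 8, where the route is rejoined without copper or heat.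

Further compounds
F1 | step 12 | 2-bromoallyl-9-borabicyclo[3.3.1]nonane adduct of 17 (boron on C13, bromine on C11; not isolated) | O=C/C=C(\C)C[C@@H](O[Si](C)(C)C(C)(C)C)/C=C(/C)[C@@H](O[Si](CC)(CC)CC)CC=C(Br)CB1C2CCCC1CCC2
F2 | step 12 | ring-closed 2-bromoallyl carbinol, the 11-bromo-12-nor analogue of hydroxy acid 20 (same spatial arrangement at C2, C6, C7, C9) | C=C(Br)[C@@H]1C[C@H](O[Si](CC)(CC)CC)/C(C)=C\[C@H](O[Si](C)(C)C(C)(C)C)C/C(C)=C/[C@H]1O
F3 | step 8 | (4R,5Z,7S)-6-methyl-7-(triethylsilyloxy)undeca-5,9,10-trien-1-yn-4-ol | C#CC[C@@H](O)/C=C(/C)[C@@H](O[Si](CC)(CC)CC)CC=C=C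
F4 | step 8 | tert-butyldimethylsilyl ether of F3 | C#CC[C@@H](O[Si](C)(C)C(C)(C)C)/C=C(/C)[C@@H](O[Si](CC)(CC)CC)CC=C=C
F5 | step 8 | (E)-alkenyl(dimethyl)alane from carboalumination of F4 (not isolated) | C[Al](C)/C=C(\C)C[C@@H](O[Si](C)(C)C(C)(C)C)/C=C(/C)[C@@H](O[Si](CC)(CC)CC)CC=C=C
F6 | step 5 | (5S,6Z)-7-iodo-6-methyl-5-(triethylsilyloxy)hept-6-en-2-yn-1-ol | OCC#CC[C@H](O[Si](CC)(CC)CC)/C(C)=C\I
F7 | step 5 | N-propargylic N-(2-nitrobenzenesulfonyl)hydrazine from F6 (not isolated) | NN(CC#CC[C@H](O[Si](CC)(CC)CC)/C(C)=C\I)S(=O)(=O)c1ccccc1[N+](=O)[O-]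
F8 | step 5 | propargylic diazene from F7 (not isolated) | N=NCC#CC[C@H](O[Si](CC)(CC)CC)/C(C)=C\I
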